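**Retrosynthetic overview**
1. Ring B: catechol (1) is perbrominated to tetrabromocatechol (2). Every free position is filled, so there is no regiochemical question.
2. Ring A: 2-amino-4,6-dibromophenol (3) already carries the OH and both Br in the right places. It is diazotised to the ortho-quinone diazide (4).
3. Key disconnection: the diaryl ether C(ring A)–O bond. It is made last, under neutral conditions, by carbene O–H insertion of 4 into one of the two equivalent OH groups of 2, through oxonium ylide (5), giving target (6).
4. No ring is formed in the route. Both benzene rings come intact from the starting materials, and there are no protecting groups and no late bromination.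

Assumption: the SMILES has no stereocentre and the diaryl ether rotates freely, so the target is achiral and "single enantiomer" simply means the compound as drawn.

**Route**

Step 1
Reactants: 1 catechol
Product: 2 3,4,5,6-tetrabromobenzene-1,2-diol (tetrabromocatechol)
Conditions: Br2 (4.4 equiv), AcOH, 20 → 90 °C, 3 h; cool, filter, recrystallise (AcOH)
Reagents that add atoms: bromine, BrBr
Why: Exhaustive electrophilic aromatic bromination: both OH groups activate all four free positions, the only possible end point is the tetrabromide, the HBr formed holds the product at the catechol rather than the quinone level, and no stereocentre is created.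

Step 2
Reactants: 3 2-amino-4,6-dibromophenol
Product: 4 2,4-dibromo-6-diazocyclohexa-2,4-dien-1-one (ortho-quinone diazide)
Conditions: t-BuONO (1.3 equiv), AcOH–MeCN (1:4), 0 °C, 1 h, dark, N2; ice-water, filter, wash acid-free with water, dry in vacuo cold; store dark, use as a dried DCE solution
Reagents that add atoms: tert-butyl nitrite, CC(C)(C)ON=O
Why: Diazotisation of an ortho-aminophenol with an alkyl nitrite in acetic acid (Knoevenagel method): the phenolic proton, acidified by two Br and the neighbouring diazonio group, is lost spontaneously so the neutral diazo-oxide is isolated, both Br sit meta to the diazo carbon and are not activated for displacement, and no stereocentre is created.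

Step 3
Reactants: 2 tetrabromocatechol (2.0 equiv); 4 2,4-dibromo-6-diazocyclohexa-2,4-dien-1-one
Product: 6 3,4,5,6-tetrabromo-2-(3,5-dibromo-2-hydroxyphenoxy)phenol (target), via oxonium ylide 5 (not isolated)
Conditions: Rh2(esp)2 (1 mol %; esp = α,α,α′,α′-tetramethyl-1,3-benzenedipropanoate), anhydrous DCE, 60 °C, dark, N2; 4 in DCE added over 4 h by syringe pump; SiO2 (hexane–EtOAc, 1 % AcOH), excess 2 recovered
Reagents that add atoms: none
Why: Proposed new method: dirhodium-catalysed quinoid-carbene O–H insertion used as a neutral, protecting-group-free diaryl ether synthesis between a monocyclic dibromo ortho-quinone diazide and a perbrominated catechol; Rh2(esp)2 (divalent rhodium, with chelating carboxylates that resist exchange with the acidic catechol) expels N2 from 4 to give a catalyst-bound, strongly electrophilic quinoid carbene, the hydrogen-bond-donating and therefore more electron-rich oxygen of 2 attacks the carbene carbon, release of rhodium rearomatises ring A to ylide 5, and an irreversible proton shift from the oxonium O to the ring A phenolate O gives 6 with the new C–O bond exactly at the former diazo carbon; the two OH groups of 2 are equivalent so only one mono-ether is possible, excess 2 and slow addition suppress double insertion and carbene dimerisation, metal catalysis at 60 °C in the dark should outrun the Wolff ring contraction, the absence of base rules out Smiles rearrangement and dibenzodioxin closure, aryl bromides are inert to the catalyst, and no stereocentre is formed; the closest known reaction type is the dirhodium-catalysed O–H insertion of 1,2-diazonaphthoquinones and para-quinone diazides into simple alcohols.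

**Compound list**
1 | catechol (benzene-1,2-diol) | Oc1ccccc1O | starting material
2 | 3,4,5,6-tetrabromobenzene-1,2-diol (tetrabromocatechol) | Oc1c(O)c(Br)c(Br)c(Br)c1Br | intermediate
3 | 2-amino-4,6-dibromophenol | Nc1cc(Br)cc(Br)c1O | starting material
4 | 2,4-dibromo-6-diazocyclohexa-2,4-dien-1-one | O=C1C(Br)=CC(Br)=CC1=[N+]=[N-] | intermediate
5 | 2,4-dibromo-6-[(2,3,4,5-tetrabromo-6-hydroxyphenyl)oxonio]phenolate (oxonium ylide) | [O-]c1c(Br)cc(Br)cc1[OH+]c1c(O)c(Br)c(Br)c(Br)c1Br | intermediate
6 | 3,4,5,6-tetrabromo-2-(3,5-dibromo-2-hydroxyphenoxy)phenol (CNP0309766.0, achiral) | Oc1c(Br)cc(Br)cc1Oc1c(O)c(Br)c(Br)c(Br)c1Br | target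

**Count**
- Total steps: 3.
- Longest linear sequence: 2 (1 → 2 → 6 or 3 → 4 → 6).

**Steps most likely to fail**

**First: step 3 (the proposed new step).**
- Risk: 2 is a poor nucleophile, so Wolff ring contraction may compete. The resulting ketene would be trapped by 2 as an aryl ester.
- Risk: carbene dimer or azine formation, a second insertion into 6, and slow N2 loss from the aromatic-zwitterionic diazo-oxide.
- Fallback (known chemistry only): it sets out from 2 and comes back at 6. Monomethylation of 2 (MeI 1.0 equiv, Li2CO3, DMF) gives 2,3,4,5-tetrabromo-6-methoxyphenol F1. Chan–Lam–Evans coupling of F1 with 2-methoxyphenylboronic acid (Cu(OAc)2, pyridine, 4 Å MS, CH2Cl2, air, rt, where aryl bromides are inert) gives 1,2,3,4-tetrabromo-5-methoxy-6-(2-methoxyphenoxy)benzene F2. BBr3 (CH2Cl2, −78 °C → rt) cleaves both methyl ethers to 3,4,5,6-tetrabromo-2-(2-hydroxyphenoxy)phenol F3. Br2 (2.05 equiv, AcOH, rt) then brominates ring A only, ortho and para to its OH, because ring B has no free position. This gives 6.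

**Second: step 2.**
- Risk: in the weakly acidic medium the diazo species could self-couple with unreacted 3.
- Risk: 4 is an energetic, light-sensitive solid that may not survive isolation in the acid-free, dry state that step 3 needs.
- Fallback: it sets out from 3 and comes back at 4, using a masked diazonium instead of direct isolation. Compound 3 is diazotised in strong acid (NaNO2, 3 M HCl, 0 °C), where the amine is fully protonated, to 3,5-dibromo-2-hydroxybenzenediazonium chloride F4. This is quenched at once with pyrrolidine/Na2CO3 to the bench-stable, chromatographable triazene 2,4-dibromo-6-[(E)-pyrrolidin-1-yldiazenyl]phenol F5. Just before step 3, F5 is cleaved with HCl in CH2Cl2 (0 °C), which returns F4. A cold aqueous NaOAc wash removes the pyrrolidinium salt and the phenolic proton. This leaves a solution of 4 that is dried, swapped into DCE and used directly.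

**Third: step 1.**
- Risk: the product may be contaminated by tribromocatechol or by partly over-oxidised quinone, and either would spoil the stoichiometry of step 3.
- Fallback: it sets out from 1 and comes back at 2, using the over-oxidation as a purification handle. Compound 1 is brominated with excess Br2 in AcOH, and the whole crude is oxidised with HNO3 in AcOH to 3,4,5,6-tetrabromocyclohexa-3,5-diene-1,2-dione F6. This deep-red quinone crystallises cleanly. It is then reduced with aqueous Na2S2O4/EtOAc to pure 2.

**Further compounds**
F1 | step 3 | 2,3,4,5-tetrabromo-6-methoxyphenol | COc1c(O)c(Br)c(Br)c(Br)c1Br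
F2 | step 3 | 1,2,3,4-tetrabromo-5-methoxy-6-(2-methoxyphenoxy)benzene | COc1ccccc1Oc1c(OC)c(Br)c(Br)c(Br)c1Br
F3 | step 3 | 3,4,5,6-tetrabromo-2-(2-hydroxyphenoxy)phenol | Oc1ccccc1Oc1c(O)c(Br)c(Br)c(Br)c1Br
F4 | step 2 | 3,5-dibromo-2-hydroxybenzenediazonium chloride | Oc1c(Br)cc(Br)cc1[N+]#N.[Cl-]
F5 | step 2 | 2,4-dibromo-6-[(E)-pyrrolidin-1-yldiazenyl]phenol | Oc1c(Br)cc(Br)cc1/N=N/N1CCCC1
F6 | step 1 | 3,4,5,6-tetrabromocyclohexa-3,5-diene-1,2-dione (o-bromanil) | O=C1C(=O)C(Br)=C(Br)C(Br)=C1Br
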